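**Numbering and assumption**

Core numbering used throughout: C1 (bridgehead with prenyl), C2 (C=O), C3 (aroyl carbon), C4 (enol carbon), C5 (bridgehead with geranyl), C6 (CH2), C7 (CH with geranyl), C8 (CMe2), C9 (bridging C=O). Ring A is C1–C2–C3–C4–C5–C9; ring B is C1–C8–C7–C6–C5–C9. "Geranyl" means (2E)-3,7-dimethylocta-2,6-dien-1-yl and "prenyl" means 3-methylbut-2-en-1-yl.

Assumption: the target is treated as the 4-hydroxy-2-oxo enol tautomer of the SMILES given; the tautomers of the β-triketone interconvert and are one compound. The SMILES reads as 1R,5R,7S with the C7 geranyl group exo.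

## Analysis of the target

Guttiferone B (27) is a type B polyprenylated acylphloroglucinol built on bicyclo[3.3.1]non-3-ene-2,9-dione. Ring A is a dearomatised acylphloroglucinol: C2, C4 and C9 carry oxygen, C3 carries the 3,4-dihydroxybenzoyl group, and C1 and C5 are quaternary bridgeheads bearing prenyl and geranyl. Ring B is a cyclohexanone that spans C1 and C5 with the bridge C6–C7–C8; C8 is a gem-dimethyl carbon and C7 carries the second geranyl group. There are three stereocenters: C1 and C5 are locked to each other by the bridge, and at C7 the geranyl group is exo, that is equatorial on the chair of ring B, cis to the side chains at C1 and C5 and trans to the C2–C3–C4 bridge. The hard bonds are C1–C8, which joins a bridgehead to the CMe2 carbon, and the bonds to quaternary C5; in addition the two bridgeheads must be told apart, although prenyl and geranyl are nearly identical close to the ring. The sensitive groups are five trisubstituted alkenes (two 1,5-dienes that cyclise under acid and can close onto an enol or phenol oxygen), an air-sensitive catechol and an acidic β-triketone. The feature the route uses: without the C1 prenyl and the C3 aroyl group, ring A has a local mirror plane through C5 and C2 that makes C1 and C3 equivalent (and C9 and C4), so that C7 is the only stereocenter that has to exist beforehand and the closure of ring B through the C1–C8 bond can break the symmetry.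

## Retrosynthetic reasoning

27 from 26. The two aryl O–Si bonds and the O–CH3 bond at C4 are cut. Base-labile protection is chosen because acid and hydrogenolysis are excluded by the five alkenes. The forward step has to free the catechol and the enol in one basic operation.

26 from 21 and 24. The C3–C(aroyl) bond is cut. C3 is the only sp2 C–H of the vinylogous ester in 21 and can be lithiated. The aroyl group is placed last because it would break the symmetry of ring A and make C3 a competing, fully substituted nucleophile in the key step. Acid chloride 24 is traced to 22 through silyl ester 23.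

21 from 18 and 19. The C1–prenyl bond is cut. In 18 the bridgehead C1–H is flanked by the C2 and C9 carbonyl groups and is the only acidic C–H. Adding prenyl after ring closure removes the prenyl/geranyl differentiation problem: which bridgehead becomes C1 is decided by the ring closure, not by an alkylation that would have to choose between two similar carbons.

18 from 15 (key disconnection). The C1–C8 bond is cut and ring B is opened. Precursor 15 is a monocyclic cross-conjugated dienone with a mirror plane through C5 and C2 in the ring, so its two enol-ether carbons are equivalent, C5 is not a stereocenter, and the only stereocenter is C7 in the side chain. The forward reaction has to generate a cation equivalent at C8 from the only 1,1-disubstituted alkene, let one enol-ether carbon attack it through a chair with the C7 geranyl equatorial, and lose the methyl group of the attacked enol ether. That one operation forms ring B, makes C1 and C5 stereogenic in the right sense relative to C7, turns C9 into the ketone and leaves the other methyl ether as the C4 protecting group the endgame needs.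

15 from 13 and 14. The C5–geranyl bond is cut. A dearomative para-allylation of phenol 13 makes C5 quaternary without creating a stereocenter, because both halves of the ring are identical.

13 from 12, and 12 from 10 and 8 through 11. The C5–C6 bond is cut as an aryl–alkyl bond. The carbon between the two methoxy groups of 10 (made from 9) is the site of directed metalation, and the side chain arrives as an sp3 electrophile with C7 already set.

8 from 7, 7 from 6, 6 from 3 and 4, 3 from 1 and 2. The C7–geranyl bond is cut next to a carbonyl group so that an auxiliary can control C7. The five-carbon unit of 2 supplies C6 (carbonyl carbon), C7 (α-carbon), C8 and its two terminal carbons (the isopropenyl group), so the later cation site is carried as an inert alkene until the key step.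

## Alternatives that were turned down

Alternative 1: the textbook double C-acylation (Effenberger-type annulation). Bonds C1–C2 and C4–C5 are cut; methyl enol ether A1 of a 2,4-digeranyl-5,5-dimethylcyclohexanone would be treated with a malonyl dihalide to give trione A2, followed by O-methylation, bridgehead prenylation and C3 aroylation.
- A1 needs its own enantioselective synthesis of a tetrasubstituted cyclohexanone, several steps for one stereocenter.
- The annulation must C-acylate a tetrasubstituted enol-ether carbon and then a CH2 next to CMe2, both in competition with O-acylation, and it liberates hydrogen chloride in the presence of four trisubstituted alkenes.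
- A2 would give two regioisomeric methyl enol ethers, of which only one has the bridgehead hydrogen next to the C2 carbonyl.
- The route ends in the same three-step endgame as the chosen one but reaches it later and with a weaker key step.

Alternative 2: dearomative [3+3] alkylative annulation of the fully substituted arene. Bonds C5–C6 and C1–C8 are cut together; acylphloroglucinol A3 would react with a β,β-dimethyl α-(acyloxymethyl) enal by alkylation and intramolecular Michael addition to give 7-formyl bicycle A4.
- The two nucleophilic ring carbons of A3 differ only in prenyl versus geranyl, five atoms from the reacting centre, so the constitutional isomer with geranyl at C1 and prenyl at C5 should form in equal amount.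
- Absolute configuration would have to come from a chiral catalyst acting on a β,β-disubstituted acceptor.
- The formyl group of A4 would still have to be turned into an (E)-geranyl chain (homologation and a trisubstituted E-alkene) on a β-triketone, which spends what the annulation wins.

Alternative 3: Claisen (Dieckmann-type) closure of ring A. The C2–C3 bond is cut; keto ester A5, with the ester and prenyl at C1 and acetyl and geranyl at C5, would be cyclised by an intramolecular Claisen condensation and then aroylated at C3.
- The three stereocenters of A5 must be built one by one on a cyclohexanone.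
- In the natural order (C7 first, then allylation of the β-dicarbonyl enolate at C5) the allyl group enters anti to the C7 substituent. That places the acyl arm cis to it and leads to the 7-endo series, whereas 27 needs the C5 geranyl cis to the C7 geranyl.
- Inverting the order means C-acylation of a fully substituted enolate, which favours O-acylation, and the sequence exceeds ten linear steps.

Key step: step 9

## Route

Step 1
Reactants: 1 (R)-4-benzyl-1,3-oxazolidin-2-one; 2 3-methylbut-2-enoyl chloride
Product: 3 (R)-4-benzyl-3-(3-methylbut-2-enoyl)-1,3-oxazolidin-2-one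
Conditions: n-BuLi, THF, −78 °C; then 2, −78 to 0 °C
Reagents that add atoms: none
Why: N-acylation of the lithiated oxazolidinone by an acid chloride is standard; no stereocenter is formed and the auxiliary center is untouched.

Step 2
Reactants: 3 (R)-4-benzyl-3-(3-methylbut-2-enoyl)-1,3-oxazolidin-2-one; 4 geranyl bromide
Product: 6 (4R)-4-benzyl-3-[(2R,4E)-5,9-dimethyl-2-(prop-1-en-2-yl)deca-4,8-dienoyl]-1,3-oxazolidin-2-one, via sodium dienolate 5 (not isolated)
Conditions: NaN(SiMe3)2, THF, −78 °C; then 4, −78 to −40 °C
Reagents that add atoms: none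
Why: γ-Deprotonation should give the chelated (Z)-dienolate, which reacts at its α-carbon (deconjugative Evans alkylation); the benzyl group of the (R)-auxiliary shields one face, so geranyl enters from the other and sets C7 as 2R, and the allylic bromide reacts by SN2 with retention of its E geometry.

Step 3
Reactants: 6 (4R)-4-benzyl-3-[(2R,4E)-5,9-dimethyl-2-(prop-1-en-2-yl)deca-4,8-dienoyl]-1,3-oxazolidin-2-one
Product: 7 (2R,4E)-5,9-dimethyl-2-(prop-1-en-2-yl)deca-4,8-dien-1-ol
Conditions: LiBH4, MeOH (1 equiv), Et2O, 0 °C
Reagents that add atoms: none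
Why: Reductive cleavage of the imide by borohydride releases the auxiliary and gives the primary alcohol; the fast reduction of the intermediate aldehyde should leave the allylic C7 center intact and the β,γ-alkene unconjugated.

Step 4
Reactants: 7 (2R,4E)-5,9-dimethyl-2-(prop-1-en-2-yl)deca-4,8-dien-1-ol
Product: 8 (2R,4E)-5,9-dimethyl-2-(prop-1-en-2-yl)deca-4,8-dien-1-yl trifluoromethanesulfonate
Conditions: Tf2O, 2,6-lutidine, CH2Cl2, −78 °C; filtered cold and used at once
Reagents that add atoms: trifluoromethanesulfonic anhydride, O=S(=O)(OS(=O)(=O)C(F)(F)F)C(F)(F)F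
Why: O-sulfonylation of a primary alcohol with a hindered base; the triflate is chosen because the β-branched carbon needs the most reactive leaving group for the coming substitution.

Step 5
Reactants: 9 3,5-dimethoxyphenol
Product: 10 (3,5-dimethoxyphenoxy)tri(propan-2-yl)silane
Conditions: iPr3SiCl, imidazole, DMF, rt
Reagents that add atoms: chlorotri(propan-2-yl)silane, CC(C)[Si](Cl)(C(C)C)C(C)C
Why: Standard silylation of a phenol; the bulky silyl ether masks the acidic proton and is a poor directing group, which keeps the coming metalation away from the positions next to it.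

Step 6
Reactants: 10 (3,5-dimethoxyphenoxy)tri(propan-2-yl)silane; 8 (2R,4E)-5,9-dimethyl-2-(prop-1-en-2-yl)deca-4,8-dien-1-yl trifluoromethanesulfonate
Product: 12 {4-[(2S,4E)-5,9-dimethyl-2-(prop-1-en-2-yl)deca-4,8-dien-1-yl]-3,5-dimethoxyphenoxy}tri(propan-2-yl)silane, via aryllithium 11 (not isolated)
Conditions: n-BuLi, TMEDA, THF, 0 °C; CuBr·SMe2 (10 mol%), then 8, −78 to −20 °C
Reagents that add atoms: none
Why: Directed ortho-metalation takes place between the two methoxy groups, and the aryl nucleophile, tempered by catalytic monovalent copper, displaces the primary triflate by SN2 (copper-catalysed aryl–alkyl coupling); C7 is one carbon away from the reacting center and keeps its configuration (the descriptor changes from R to S only through the priority rules).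

Step 7
Reactants: 12 {4-[(2S,4E)-5,9-dimethyl-2-(prop-1-en-2-yl)deca-4,8-dien-1-yl]-3,5-dimethoxyphenoxy}tri(propan-2-yl)silane
Product: 13 4-[(2S,4E)-5,9-dimethyl-2-(prop-1-en-2-yl)deca-4,8-dien-1-yl]-3,5-dimethoxyphenol
Conditions: Bu4NF, THF, 0 °C; aq. NH4Cl
Reagents that add atoms: none
Why: Fluoride cleaves the aryl silyl ether selectively; nothing else in the molecule responds to fluoride.

Step 8
Reactants: 13 4-[(2S,4E)-5,9-dimethyl-2-(prop-1-en-2-yl)deca-4,8-dien-1-yl]-3,5-dimethoxyphenol; 14 geraniol
Product: 15 4-[(2E)-3,7-dimethylocta-2,6-dien-1-yl]-4-[(2S,4E)-5,9-dimethyl-2-(prop-1-en-2-yl)deca-4,8-dien-1-yl]-3,5-dimethoxycyclohexa-2,5-dien-1-one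
Conditions: Pd(OAc)2 (5 mol%), PPh3 (20 mol%), Ti(OiPr)4 (25 mol%), 4 Å molecular sieves, benzene, 50 °C
Reagents that add atoms: none
Why: Dearomative para-selective Tsuji–Trost allylation of a 4-substituted 3,5-dimethoxyphenol with an allylic alcohol activated by the titanium alkoxide: O-allyl ethers re-ionise, the para carbon flanked by two methoxy donors is the most nucleophilic carbon of the titanium phenoxide, and attack at the CH2 terminus of the π-geranyl complex of palladium should give the linear E product. C5 becomes quaternary but not stereogenic, because the two halves of the ring are identical.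

Step 9
Reactants: 15 4-[(2E)-3,7-dimethylocta-2,6-dien-1-yl]-4-[(2S,4E)-5,9-dimethyl-2-(prop-1-en-2-yl)deca-4,8-dien-1-yl]-3,5-dimethoxycyclohexa-2,5-dien-1-one
Product: 18 (1S,5R,7S)-5,7-bis[(2E)-3,7-dimethylocta-2,6-dien-1-yl]-4-methoxy-8,8-dimethylbicyclo[3.3.1]non-3-ene-2,9-dione, via tertiary C8 radical 16 (not isolated), via C9 oxocarbenium triflate 17 (not isolated)
Conditions: Co(salen) (5 mol%; [N,N′-bis(3,5-di-tert-butylsalicylidene)cyclohexane-1,2-diaminato]cobalt, C36H52CoN2O2, divalent cobalt), N-fluoro-2,4,6-trimethylpyridinium triflate (1.3 equiv), PhSiH3 (1.2 equiv, slow addition), PhCF3, 0 °C to rt; aq. NaHCO3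
Reagents that add atoms: none
Why: Proposed new method: a cobalt hydride formed from Co(salen), the N-fluoropyridinium oxidant and PhSiH3 should transfer a hydrogen atom to the CH2 terminus of the isopropenyl group, the only 1,1-disubstituted alkene among seven C=C bonds, to give radical 16, which is oxidised through an alkylcobalt species to a C8 cation equivalent; the closest known reaction type is cobalt-catalysed hydrogen-atom-transfer/radical–polar-crossover hydrofunctionalisation of unactivated alkenes with intramolecular carbon π-nucleophiles (hydroarylation, polyene bicyclisation), here extended to the α-carbon of a vinylogous ester. One of the two enol-ether carbons next to the ring carbonyl then attacks C8 and forms the C1–C8 bond; ring B closes in a six-membered mode that is endo with respect to the C1=C9 enol ether (both carbons end in the new ring), through a chair in which C8 approaches perpendicular to the dienone plane. The two enol-ether carbons differ only through C7: attack by one places the C7 geranyl group equatorial (exo), attack by the other would force it axial over the C2–C3–C4 bridge or require a boat, so C7 (S) decides which carbon becomes C1 and thereby fixes C5 (R) and C1 (S in 18), while the bridge allows only the cis junction. Oxocarbenium ion 17 cannot lose a proton, because the enol ether would sit at a bridgehead, and should pass its methyl group to the 2,4,6-trimethylpyridine released from the oxidant, which leaves the C9 ketone and keeps the other enol ether as the C4 protecting group. Attack by a methoxy oxygen would give a trialkyloxonium ion that re-ionises, the C2′=C3′ alkene of the C5 geranyl group (the only other six-ring nucleophile) is less nucleophilic than the donor-substituted enol-ether carbon, and the near alkene of the C7 geranyl group could only close a four- or five-membered ring. Chemoselectivity of the hydrogen atom transfer rests on the lower substitution of the isopropenyl group, and slow addition of the silane limits hydride reduction of 17.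

Step 10
Reactants: 18 (1S,5R,7S)-5,7-bis[(2E)-3,7-dimethylocta-2,6-dien-1-yl]-4-methoxy-8,8-dimethylbicyclo[3.3.1]non-3-ene-2,9-dione; 19 prenyl bromide
Product: 21 (1S,5R,7S)-5,7-bis[(2E)-3,7-dimethylocta-2,6-dien-1-yl]-4-methoxy-8,8-dimethyl-1-(3-methylbut-2-en-1-yl)bicyclo[3.3.1]non-3-ene-2,9-dione, via bridgehead lithium enolate 20 (not isolated)
Conditions: LiN(iPr)2, THF, −78 °C; then 19, −78 to −40 °C
Reagents that add atoms: none
Why: The bridgehead C1–H lies between the C2 and C9 carbonyl groups and is the α′ position of the vinylogous ester, so the amide base should remove it regioselectively (bridgehead lithiation of enol ethers of bicyclo[3.3.1]nonane-2,4,9-triones is known); the carbanion-like enolate is C-alkylated by the allylic bromide with retention, as the bridgehead geometry demands.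

Step 11
Reactants: 22 3,4-dihydroxybenzoic acid
Product: 23 tert-butyldimethylsilyl 3,4-bis(tert-butyldimethylsilyloxy)benzoate
Conditions: t-BuMe2SiCl (3.5 equiv), imidazole, DMF, rt
Reagents that add atoms: tert-butyl(chloro)dimethylsilane, CC(C)(C)[Si](C)(C)Cl
Why: Exhaustive silylation of both phenols and the acid is routine and gives a catechol protection that is later removed by base.

Step 12
Reactants: 23 tert-butyldimethylsilyl 3,4-bis(tert-butyldimethylsilyloxy)benzoate
Product: 24 3,4-bis(tert-butyldimethylsilyloxy)benzoyl chloride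
Conditions: (COCl)2, DMF (cat.), CH2Cl2, 0 °C to rt
Reagents that add atoms: oxalyl chloride, O=C(Cl)C(Cl)=O
Why: Silyl esters are converted directly into acid chlorides by the Vilsmeier reagent under neutral conditions, so the aryl silyl ethers remain.

Step 13
Reactants: 21 (1S,5R,7S)-5,7-bis[(2E)-3,7-dimethylocta-2,6-dien-1-yl]-4-methoxy-8,8-dimethyl-1-(3-methylbut-2-en-1-yl)bicyclo[3.3.1]non-3-ene-2,9-dione; 24 3,4-bis(tert-butyldimethylsilyloxy)benzoyl chloride
Product: 26 (1R,5R,7S)-3-[3,4-bis(tert-butyldimethylsilyloxy)benzoyl]-5,7-bis[(2E)-3,7-dimethylocta-2,6-dien-1-yl]-4-methoxy-8,8-dimethyl-1-(3-methylbut-2-en-1-yl)bicyclo[3.3.1]non-3-ene-2,9-dione, via C3 vinyllithium 25 (not isolated)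
Conditions: lithium 2,2,6,6-tetramethylpiperidide (LiNC9H18), THF, −78 °C; then 24, −78 °C
Reagents that add atoms: none
Why: With C1 now quaternary, the only acidic C–H is the vinylic C3–H of the vinylogous ester, which the hindered amide should remove (α-lithiation of a β-alkoxy enone, known on this bicyclic class), and the vinyllithium is acylated by the acid chloride; the change of the C1 descriptor from S to R reflects the priority rules only.

Step 14
Reactants: 26 (1R,5R,7S)-3-[3,4-bis(tert-butyldimethylsilyloxy)benzoyl]-5,7-bis[(2E)-3,7-dimethylocta-2,6-dien-1-yl]-4-methoxy-8,8-dimethyl-1-(3-methylbut-2-en-1-yl)bicyclo[3.3.1]non-3-ene-2,9-dione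
Product: 27 guttiferone B, (1R,5R,7S)-3-(3,4-dihydroxybenzoyl)-5,7-bis[(2E)-3,7-dimethylocta-2,6-dien-1-yl]-4-hydroxy-8,8-dimethyl-1-(3-methylbut-2-en-1-yl)bicyclo[3.3.1]non-3-ene-2,9-dione
Conditions: LiOH, 1,4-dioxane/H2O (degassed, argon), 90 °C; then 1 M HCl to pH 3, 0 °C
Reagents that add atoms: lithium hydroxide (oxygen of the C4 enol), [Li+].[OH-]
Why: Hydroxide should add to C4 of the vinylogous ester and expel methoxide (addition–elimination, known for methyl enol ethers of this class) and cleave both aryl silyl ethers; the alkenes and the three stereocenters, none of which is enolisable, are not affected, and exclusion of air protects the catecholate.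

## Compound list

1 | (R)-4-benzyl-1,3-oxazolidin-2-one | O=C1N[C@H](Cc2ccccc2)CO1 | starting material
2 | 3-methylbut-2-enoyl chloride | CC(C)=CC(Cl)=O | starting material
3 | (R)-4-benzyl-3-(3-methylbut-2-enoyl)-1,3-oxazolidin-2-one | CC(C)=CC(=O)N1[C@H](Cc2ccccc2)COC1=O | intermediate
4 | geranyl bromide, (2E)-1-bromo-3,7-dimethylocta-2,6-diene | CC(C)=CCC/C(C)=C/CBr | starting material
5 | sodium (Z)-dienolate of 3 | C=C(C)/C=C(\[O-])N1[C@H](Cc2ccccc2)COC1=O.[Na+] | intermediate
6 | (4R)-4-benzyl-3-[(2R,4E)-5,9-dimethyl-2-(prop-1-en-2-yl)deca-4,8-dienoyl]-1,3-oxazolidin-2-one | C=C(C)[C@@H](C/C=C(\C)CCC=C(C)C)C(=O)N1[C@H](Cc2ccccc2)COC1=O | intermediate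
7 | (2R,4E)-5,9-dimethyl-2-(prop-1-en-2-yl)deca-4,8-dien-1-ol | OC[C@H](C/C=C(\C)CCC=C(C)C)C(C)=C | intermediate
8 | (2R,4E)-5,9-dimethyl-2-(prop-1-en-2-yl)deca-4,8-dien-1-yl trifluoromethanesulfonate | O=S(=O)(OC[C@H](C/C=C(\C)CCC=C(C)C)C(C)=C)C(F)(F)F | intermediate
9 | 3,5-dimethoxyphenol | COc1cc(O)cc(OC)c1 | starting material
10 | (3,5-dimethoxyphenoxy)tri(propan-2-yl)silane | COc1cc(O[Si](C(C)C)(C(C)C)C(C)C)cc(OC)c1 | intermediate
11 | [2,6-dimethoxy-4-(triisopropylsilyloxy)phenyl]lithium | [Li]c1c(OC)cc(O[Si](C(C)C)(C(C)C)C(C)C)cc1OC | intermediate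
12 | {4-[(2S,4E)-5,9-dimethyl-2-(prop-1-en-2-yl)deca-4,8-dien-1-yl]-3,5-dimethoxyphenoxy}tri(propan-2-yl)silane | COc1cc(O[Si](C(C)C)(C(C)C)C(C)C)cc(OC)c1C[C@H](C/C=C(\C)CCC=C(C)C)C(C)=C | intermediate
13 | 4-[(2S,4E)-5,9-dimethyl-2-(prop-1-en-2-yl)deca-4,8-dien-1-yl]-3,5-dimethoxyphenol | COc1cc(O)cc(OC)c1C[C@H](C/C=C(\C)CCC=C(C)C)C(C)=C | intermediate
14 | geraniol, (2E)-3,7-dimethylocta-2,6-dien-1-ol | CC(C)=CCC/C(C)=C/CO | starting material
15 | 4-[(2E)-3,7-dimethylocta-2,6-dien-1-yl]-4-[(2S,4E)-5,9-dimethyl-2-(prop-1-en-2-yl)deca-4,8-dien-1-yl]-3,5-dimethoxycyclohexa-2,5-dien-1-one | O=C1C=C(OC)C(C/C=C(\C)CCC=C(C)C)(C[C@H](C/C=C(\C)CCC=C(C)C)C(C)=C)C(OC)=C1 | intermediate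
16 | tertiary C8 radical derived from 15 | O=C1C=C(OC)C(C/C=C(\C)CCC=C(C)C)(C[C@H](C/C=C(\C)CCC=C(C)C)[C](C)C)C(OC)=C1 | intermediate
17 | bicyclic C9 O-methyl oxocarbenium triflate | CC(C)=CCC/C(C)=C/C[C@H]1C[C@@]2(C/C=C(\C)CCC=C(C)C)C(=[O+]C)[C@H](C(=O)C=C2OC)C1(C)C.[O-]S(=O)(=O)C(F)(F)F | intermediate
18 | (1S,5R,7S)-5,7-bis[(2E)-3,7-dimethylocta-2,6-dien-1-yl]-4-methoxy-8,8-dimethylbicyclo[3.3.1]non-3-ene-2,9-dione | CC(C)=CCC/C(C)=C/C[C@H]1C[C@@]2(C/C=C(\C)CCC=C(C)C)C(=O)[C@H](C(=O)C=C2OC)C1(C)C | intermediate
19 | prenyl bromide, 1-bromo-3-methylbut-2-ene | CC(C)=CCBr | starting material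
20 | bridgehead (C1) lithium enolate of 18, drawn as the C-lithio form | CC(C)=CCC/C(C)=C/C[C@H]1C[C@@]2(C/C=C(\C)CCC=C(C)C)C(=O)[C@]([Li])(C(=O)C=C2OC)C1(C)C | intermediate
21 | (1S,5R,7S)-5,7-bis[(2E)-3,7-dimethylocta-2,6-dien-1-yl]-4-methoxy-8,8-dimethyl-1-(3-methylbut-2-en-1-yl)bicyclo[3.3.1]non-3-ene-2,9-dione | CC(C)=CCC/C(C)=C/C[C@H]1C[C@@]2(C/C=C(\C)CCC=C(C)C)C(=O)[C@](CC=C(C)C)(C(=O)C=C2OC)C1(C)C | intermediate
22 | 3,4-dihydroxybenzoic acid | O=C(O)c1ccc(O)c(O)c1 | starting material
23 | tert-butyldimethylsilyl 3,4-bis(tert-butyldimethylsilyloxy)benzoate | CC(C)(C)[Si](C)(C)OC(=O)c1ccc(O[Si](C)(C)C(C)(C)C)c(O[Si](C)(C)C(C)(C)C)c1 | intermediate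
24 | 3,4-bis(tert-butyldimethylsilyloxy)benzoyl chloride | O=C(Cl)c1ccc(O[Si](C)(C)C(C)(C)C)c(O[Si](C)(C)C(C)(C)C)c1 | intermediate
25 | C3 vinyllithium of 21 | CC(C)=CCC/C(C)=C/C[C@H]1C[C@@]2(C/C=C(\C)CCC=C(C)C)C(=O)[C@](CC=C(C)C)(C(=O)C([Li])=C2OC)C1(C)C | intermediate
26 | (1R,5R,7S)-3-[3,4-bis(tert-butyldimethylsilyloxy)benzoyl]-5,7-bis[(2E)-3,7-dimethylocta-2,6-dien-1-yl]-4-methoxy-8,8-dimethyl-1-(3-methylbut-2-en-1-yl)bicyclo[3.3.1]non-3-ene-2,9-dione | CC(C)=CCC/C(C)=C/C[C@H]1C[C@@]2(C/C=C(\C)CCC=C(C)C)C(=O)[C@](CC=C(C)C)(C(=O)C(C(=O)c3ccc(O[Si](C)(C)C(C)(C)C)c(O[Si](C)(C)C(C)(C)C)c3)=C2OC)C1(C)C | intermediate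
27 | guttiferone B | CC(C)=CCC/C(C)=C/C[C@H]1C[C@@]2(C/C=C(\C)CCC=C(C)C)C(=O)[C@](CC=C(C)C)(C(=O)C(C(=O)c3ccc(O)c(O)c3)=C2O)C1(C)C | target

## Step count and least certain steps

Total step count: 14. Longest linear sequence: 11 steps (steps 1, 2, 3, 4, 6, 7, 8, 9, 10, 13, 14); steps 5, 11 and 12 are side branches.

Step 9 (key step, proposed new method). Four things may go wrong.
- The C8 cation equivalent may be captured by the C2′=C3′ alkene of the C5 geranyl group, which also closes a six-membered ring, instead of by the enol-ether carbon.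
- Reversible hydrogen atom transfer may move the isopropenyl double bond into the C7=C8 position and so erase the C7 configuration.
- The silane may reduce the oxocarbenium ion before the methyl transfer.
- The tertiary radical may add to C9 in a 5-exo mode before it is oxidised.

The fallback uses known chemistry and separates cation generation from the hydride source. It sets out from 15: cobalt-catalysed Markovnikov hydrochlorination by hydrogen atom transfer (Co(BF4)2·6H2O with a Schiff-base ligand, PhSiH3, p-toluenesulfonyl chloride, t-BuOOH, EtOH), selective for the least substituted alkene, should give the tertiary chloride F1. F1 is then ionised with AgOSO2CF3 and 2,6-di-tert-butyl-4-methylpyridine in CH2Cl2 at −40 °C, a silver-assisted α-tert-alkylation of an enol ether in the absence of free acid and of any hydride donor. Aqueous NaHCO3 hydrolyses the oxocarbenium ion, and the sequence comes back to the route at 18.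

Step 8. The allylation may take place at an unsubstituted ortho carbon, which would rearomatise, or stop at the O-allyl ether, because the para carbon is flanked by two methoxy groups and a β-branched chain. The π-geranyl complex may also lose its E geometry by π–σ–π isomerisation when the nucleophile is slow. The fallback builds the quaternary carbon by two carbanion alkylations and bypasses steps 5 to 8. It sets out from 8 and 4: commercial 1,5-dimethoxycyclohexa-1,4-diene is deprotonated at C6 with t-BuLi (THF, −78 °C) and alkylated with 8 to the monoalkylated diene F2. A second deprotonation and alkylation with 4 gives the dialkylated diene F3. Oxidation of its doubly allylic CH2 group (pyridinium dichromate, (C5H5NH)2Cr2O7, t-BuOOH, Celite, benzene), a known conversion of 1,4-cyclohexadienes into cyclohexa-2,5-dienones, comes back to the route at 15.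

Step 6. The basic aryl metal may eliminate the β-branched triflate, whose β-hydrogen at C7 is allylic, or the substitution at the hindered carbon between two methoxy groups may be slow enough for the triflate to decompose. The fallback replaces the SN2 reaction by a Negishi cross-coupling. It sets out from 7 and 11: 7 is converted with I2, PPh3 and imidazole into the iodide F4, and zinc dust with LiCl in THF inserts to give the alkylzinc iodide F5. Aryllithium 11 is quenched with I2 to the aryl iodide F6. Coupling of F5 and F6 with Pd(OAc)2 and 2-dicyclohexylphosphino-2′,6′-dimethoxybiphenyl (zerovalent palladium formed in situ) in THF comes back to the route at 12.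

Step 10. Deprotonation may occur at the vinylic C3–H instead of the bridgehead, or the hindered bridgehead enolate next to CMe2 may react at oxygen or not at all. The fallback reverses the order of the two lithiations. It sets out from 18: lithium 2,2,6,6-tetramethylpiperidide and 24 give the C3-aroylated bridgehead-H diketone F7, in which C3 is blocked and C1–H is the only acidic hydrogen. LiN(iPr)2 followed by 19 then prenylates C1 and comes back to the route at 26.

## Further compounds

F1 | step 9 | 4-[(2S,4E)-2-(2-chloropropan-2-yl)-5,9-dimethyldeca-4,8-dien-1-yl]-4-[(2E)-3,7-dimethylocta-2,6-dien-1-yl]-3,5-dimethoxycyclohexa-2,5-dien-1-one | O=C1C=C(OC)C(C/C=C(\C)CCC=C(C)C)(C[C@H](C/C=C(\C)CCC=C(C)C)C(C)(C)Cl)C(OC)=C1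
F2 | step 8 | 6-[(2S,4E)-5,9-dimethyl-2-(prop-1-en-2-yl)deca-4,8-dien-1-yl]-1,5-dimethoxycyclohexa-1,4-diene | COC1=CCC=C(OC)C1C[C@H](C/C=C(\C)CCC=C(C)C)C(C)=C
F3 | step 8 | 6-[(2E)-3,7-dimethylocta-2,6-dien-1-yl]-6-[(2S,4E)-5,9-dimethyl-2-(prop-1-en-2-yl)deca-4,8-dien-1-yl]-1,5-dimethoxycyclohexa-1,4-diene | COC1=CCC=C(OC)C1(C/C=C(\C)CCC=C(C)C)C[C@H](C/C=C(\C)CCC=C(C)C)C(C)=C
F4 | step 6 | (2R,4E)-1-iodo-5,9-dimethyl-2-(prop-1-en-2-yl)deca-4,8-diene | IC[C@H](C/C=C(\C)CCC=C(C)C)C(C)=C
F5 | step 6 | [(2R,4E)-5,9-dimethyl-2-(prop-1-en-2-yl)deca-4,8-dien-1-yl]zinc iodide | I[Zn]C[C@H](C/C=C(\C)CCC=C(C)C)C(C)=C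
F6 | step 6 | (4-iodo-3,5-dimethoxyphenoxy)tri(propan-2-yl)silane | COc1cc(O[Si](C(C)C)(C(C)C)C(C)C)cc(OC)c1I
F7 | step 10 | (1R,5R,7S)-3-[3,4-bis(tert-butyldimethylsilyloxy)benzoyl]-5,7-bis[(2E)-3,7-dimethylocta-2,6-dien-1-yl]-4-methoxy-8,8-dimethylbicyclo[3.3.1]non-3-ene-2,9-dione | CC(C)=CCC/C(C)=C/C[C@H]1C[C@@]2(C/C=C(\C)CCC=C(C)C)C(=O)[C@H](C(=O)C(C(=O)c3ccc(O[Si](C)(C)C(C)(C)C)c(O[Si](C)(C)C(C)(C)C)c3)=C2OC)C1(C)C
A1 | alternative 1 | (4S)-2,4-bis[(2E)-3,7-dimethylocta-2,6-dien-1-yl]-1-methoxy-5,5-dimethylcyclohex-1-ene | COC1=C(C/C=C(\C)CCC=C(C)C)C[C@H](C/C=C(\C)CCC=C(C)C)C(C)(C)C1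
A2 | alternative 1 | (1S,5R,7S)-5,7-bis[(2E)-3,7-dimethylocta-2,6-dien-1-yl]-8,8-dimethylbicyclo[3.3.1]nonane-2,4,9-trione | CC(C)=CCC/C(C)=C/C[C@H]1C[C@@]2(C/C=C(\C)CCC=C(C)C)C(=O)[C@H](C(=O)CC2=O)C1(C)C
A3 | alternative 2 | (3,4-dihydroxyphenyl){3-[(2E)-3,7-dimethylocta-2,6-dien-1-yl]-2,4,6-trihydroxy-5-(3-methylbut-2-en-1-yl)phenyl}methanone | CC(C)=CCc1c(O)c(C/C=C(\C)CCC=C(C)C)c(O)c(C(=O)c2ccc(O)c(O)c2)c1O
A4 | alternative 2 | (1R,5R,7S)-3-(3,4-dihydroxybenzoyl)-5-[(2E)-3,7-dimethylocta-2,6-dien-1-yl]-4-hydroxy-8,8-dimethyl-1-(3-methylbut-2-en-1-yl)-2,9-dioxobicyclo[3.3.1]non-3-ene-7-carbaldehyde | O=C[C@H]1C[C@@]2(C/C=C(\C)CCC=C(C)C)C(=O)[C@](CC=C(C)C)(C(=O)C(C(=O)c3ccc(O)c(O)c3)=C2O)C1(C)C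
A5 | alternative 3 | methyl 3-acetyl-3,5-bis[(2E)-3,7-dimethylocta-2,6-dien-1-yl]-6,6-dimethyl-1-(3-methylbut-2-en-1-yl)-2-oxocyclohexane-1-carboxylate with the configuration that leads to 27 | COC(=O)[C@@]1(CC=C(C)C)C(=O)[C@@](C/C=C(\C)CCC=C(C)C)(C(C)=O)C[C@H](C/C=C(\C)CCC=C(C)C)C1(C)C
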